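**Retrosynthetic overview**

1. Numbering: seven-membered ring C1(O-angelate)–C2–C3(Me)–C4–C5(OH)–C6(Me)–C10, five-membered ring C6–C7–C8–C9(OH, iPr)–C10. The target comes from hydroxyl-directed epoxidation of C3=C4 (from the C5–OH face) and angeloylation of C1–OH on a trans-fused bicyclo[5.3.0]decenediol.
2. The seven-membered ring is the second ring, closed by ring-closing metathesis at C3=C4. The C1–C2 bond comes from a chelation-controlled methallyl addition to the C1 aldehyde released from a β-lactone.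
3. Key disconnection, first ring: C9–C10, closed by aldol-lactonisation of an acyclic keto acid to a cyclopentane-fused β-lactone. Enabling feature: on the ring C6–C7–C8–C9–C10 the tertiary C9–O bond and the C10–C1 bond are cis, so O9 and C1 can be tied into a temporary four-membered O9–C1(=O) lactone that is not in the target. This ring fixes C9/C10, makes the aldol irreversible and keeps C1 as an acyl donor.
4. The keto acid comes from a catalytic asymmetric allylboration of (E)-but-2-enal with an (E)-γ,γ-disubstituted allylboronate (C5–C6 bond, both stereocentres), followed by vinyl → CH2CO2H.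
5. The allylboronate comes from geranyl acetate (6,7-epoxidation, Meinwald rearrangement to the isopropyl ketone, allylic borylation). Ring order: cyclopentane with temporary β-lactone (step 8), cycloheptene (step 10), epoxide (step 13).

Key step: step 8

Remark: the locants C1–C10 above are used in the Why lines; the systematic names carry their own locants. Epoxide 2 is used as the racemate because its stereocentre is erased in step 2. But-2-enal is used as the E isomer.

**Route**

Step 1
Reactants: 1 geranyl acetate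
Product: 2 (2E)-6,7-epoxy-3,7-dimethyloct-2-en-1-yl acetate (racemic)
Conditions: mCPBA, NaHCO3, CH2Cl2, 0 °C
Reagents that add atoms: 3-chloroperoxybenzoic acid, O=C(OO)c1cccc(Cl)c1
Why: Prilezhaev epoxidation should select the electron-rich 6,7-alkene because the 2,3-alkene is deactivated by the allylic acetate; the new stereocentre is uncontrolled and is erased in step 2.

Step 2
Reactants: 2 (2E)-6,7-epoxy-3,7-dimethyloct-2-en-1-yl acetate
Product: 3 (2E)-3,7-dimethyl-6-oxooct-2-en-1-yl acetate
Conditions: BF3·OEt2 (cat.), CH2Cl2, −78 → 0 °C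
Reagents that add atoms: none
Why: Meinwald rearrangement, in which Lewis-acid opening at the tertiary epoxide carbon and a 1,2-hydride shift should give the isopropyl ketone, the acetate-deactivated alkene being a poor cation trap.

Step 3
Reactants: 3 (2E)-3,7-dimethyl-6-oxooct-2-en-1-yl acetate; 4 bis(pinacolato)diboron
Product: 5 (6E)-2,6-dimethyl-8-(4,4,5,5-tetramethyl-1,3,2-dioxaborolan-2-yl)oct-6-en-3-one
Conditions: Pd2(dba)3 (cat.), DMSO, 50 °C
Reagents that add atoms: none
Why: Miyaura-type palladium-catalysed borylation of an allylic acetate (π-allyl formation, transmetallation, reductive elimination at the unhindered terminus) should give the linear allylboronate with the E geometry kept and the ketone untouched.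

Step 4
Reactants: 5 (6E)-2,6-dimethyl-8-(4,4,5,5-tetramethyl-1,3,2-dioxaborolan-2-yl)oct-6-en-3-one; 6 (2E)-but-2-enal
Product: 8 (6S,7R,8E)-6-ethenyl-7-hydroxy-2,6-dimethyldec-8-en-3-one, via pinacol borate ester 7 (not isolated)
Conditions: (S)-3,3′-bis(2,4,6-triisopropylphenyl)-1,1′-binaphthyl-2,2′-diyl hydrogen phosphate [(S)-TRIP] (5 mol %), 4 Å MS, toluene, −30 °C → rt; aqueous work-up
Reagents that add atoms: none
Why: Chiral-phosphoric-acid-catalysed allylboration through a closed chair transition state, in which the E boronate places the C6 methyl syn and the oxoalkyl chain anti to the new C5 hydroxyl (zigzag C4–C5–C6–C10) and the acid, hydrogen-bonded to a boronate oxygen, should direct C6 to the Si face of the aldehyde, so that C5 and C6 are set together.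

Step 5
Reactants: 8 (6S,7R,8E)-6-ethenyl-7-hydroxy-2,6-dimethyldec-8-en-3-one
Product: 9 (6S,7R,8E)-7-[(tert-butyldimethylsilyl)oxy]-6-ethenyl-2,6-dimethyldec-8-en-3-one
Conditions: TBSOTf, 2,6-lutidine, CH2Cl2, −78 °C
Reagents that add atoms: tert-butyldimethylsilyl triflate, C[Si](C)(OS(=O)(=O)C(F)(F)F)C(C)(C)C
Why: Silyl ether formation on the hindered secondary alcohol, which should stop O5 from capturing the activated C1 acyl group in step 8 and from competing in the acylation of step 11.

Step 6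
Reactants: 9 (6S,7R,8E)-7-[(tert-butyldimethylsilyl)oxy]-6-ethenyl-2,6-dimethyldec-8-en-3-one
Product: 11 (6S,7R,8E)-7-[(tert-butyldimethylsilyl)oxy]-6-(2-hydroxyethyl)-2,6-dimethyldec-8-en-3-one, via catechol alkylboronate 10 (not isolated)
Conditions: catecholborane, RhCl(PPh3)3 (cat.), THF, 0 °C → rt; then NaOH, H2O2, 0 °C
Reagents that add atoms: catecholborane, B1Oc2ccccc2O1 (boron carried only as far as 10); hydrogen peroxide, OO
Why: Rhodium-catalysed hydroboration then oxidation should be chemoselective for the terminal vinyl group over the ketone and the 1,2-disubstituted alkene and place the oxygen on the terminal carbon (anti-Markovnikov), which becomes C1.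

Step 7
Reactants: 11 (6S,7R,8E)-7-[(tert-butyldimethylsilyl)oxy]-6-(2-hydroxyethyl)-2,6-dimethyldec-8-en-3-one
Product: 13 (3S)-3-{(1R,2E)-1-[(tert-butyldimethylsilyl)oxy]but-2-en-1-yl}-3,7-dimethyl-6-oxooctanoic acid, via keto aldehyde 12 (not isolated)
Conditions: TEMPO (cat.), PhI(OAc)2, MeCN/H2O, rt
Reagents that add atoms: water, O
Why: TEMPO (oxoammonium) oxidation of the primary alcohol to the aldehyde and, through its hydrate, to the acid should leave the silyl ether, the alkene and the ketone untouched.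

Step 8
Reactants: 13 (3S)-3-{(1R,2E)-1-[(tert-butyldimethylsilyl)oxy]but-2-en-1-yl}-3,7-dimethyl-6-oxooctanoic acid
Product: 14 (1R,2S,5R)-2-{(1R,2E)-1-[(tert-butyldimethylsilyl)oxy]but-2-en-1-yl}-2-methyl-5-(propan-2-yl)-6-oxabicyclo[3.2.0]heptan-7-one
Conditions: 2-bromo-1-propylpyridinium triflate, 4-pyrrolidinopyridine, iPr2NEt, CH2Cl2, rt, slow addition of 13
Reagents that add atoms: none
Why: Nucleophile-promoted aldol-lactonisation, the known bis-cyclisation of keto acids to cyclopentane-fused β-lactones: the pyridinium salt activates the acid, 4-pyrrolidinopyridine turns it into an acylammonium ion whose α-carbon C10 is deprotonated by the amine (the ketone is far less acidic and C6 is quaternary), and the ammonium enolate adds to the C9 ketone before the aldolate oxygen acylates itself on C1 and releases the promoter. The C9–C10 bond closes the cyclopentane C6–C7–C8–C9–C10 in a 5-(enolexo)-exo-trig aldol, and the O9–C1 bond closes the temporary four-membered lactone in a 4-exo-trig acyl substitution. Only the aldolate with O9 and C1 cis can lactonise while the trans aldolate can only revert, so the C9/C10 relationship (oxygen cis to C1, isopropyl cis to H10) is enforced by the lactone ring and made irreversible. The configuration of C10 relative to the existing C6 is decided in the ring-forming transition state, where the bulky acylammonium carbon C1 is vicinal to C6 and should take the face of the small methyl group, anti to the silyloxybutenyl branch; this gives the C5/C1 trans relationship needed for the trans ring fusion. The step needs chemoselective enolisation and one closure mode, secured by the silyl ether on O5 (no competing γ-lactone) and by the three-carbon tether C6–C7–C8 (only a five-membered ring can form). In one operation the acyclic precursor should gain the carbocycle, the tertiary carbinol C9, the C10 stereocentre and an activated C1 for the next C–C bond.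

Step 9
Reactants: 14 (1R,2S,5R)-2-{(1R,2E)-1-[(tert-butyldimethylsilyl)oxy]but-2-en-1-yl}-2-methyl-5-(propan-2-yl)-6-oxabicyclo[3.2.0]heptan-7-one; 15 (2-methylprop-2-en-1-yl)magnesium chloride
Product: 17 (1R,2S,3S)-3-{(1R,2E)-1-[(tert-butyldimethylsilyl)oxy]but-2-en-1-yl}-2-[(1S)-1-hydroxy-3-methylbut-3-en-1-yl]-3-methyl-1-(propan-2-yl)cyclopentan-1-ol, via hydroxy aldehyde 16 (not isolated)
Conditions: DIBAL-H (1.05 equiv), CH2Cl2, −78 °C; then 15, THF, −78 → −40 °C; Rochelle salt work-up
Reagents that add atoms: none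
Why: Partial reduction of the β-lactone followed by in-situ Grignard addition under Cram-chelate (1,3-chelation) control: in the six-membered O9–Al–O1 chelate cis-fused to the cyclopentane the nucleophile should attack the convex face away from C6 and its methyl group, which sets C1 with its oxygen 1,3-anti to O9.

Step 10
Reactants: 17 (1R,2S,3S)-3-{(1R,2E)-1-[(tert-butyldimethylsilyl)oxy]but-2-en-1-yl}-2-[(1S)-1-hydroxy-3-methylbut-3-en-1-yl]-3-methyl-1-(propan-2-yl)cyclopentan-1-ol
Product: 18 (1S,2S,6R,7S,10R)-6-[(tert-butyldimethylsilyl)oxy]-4,7-dimethyl-10-(propan-2-yl)bicyclo[5.3.0]dec-4-ene-2,10-diol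
Conditions: second-generation Hoveyda–Grubbs catalyst (5 mol %), toluene, 80 °C
Reagents that add atoms: none
Why: Ring-closing metathesis between the methallyl alkene and the propenyl group (loss of propene) should close the seven-membered ring as a Z-trisubstituted alkene; the two arms are trans on the cyclopentane, so the ring fusion is trans by construction.

Step 11
Reactants: 18 (1S,2S,6R,7S,10R)-6-[(tert-butyldimethylsilyl)oxy]-4,7-dimethyl-10-(propan-2-yl)bicyclo[5.3.0]dec-4-ene-2,10-diol; 19 angelic acid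
Product: 21 (1S,2S,6R,7S,10R)-6-[(tert-butyldimethylsilyl)oxy]-10-hydroxy-4,7-dimethyl-10-(propan-2-yl)bicyclo[5.3.0]dec-4-en-2-yl (2Z)-2-methylbut-2-enoate, via mixed anhydride 20 (not isolated)
Conditions: 19, 2,4,6-trichlorobenzoyl chloride, Et3N, toluene, rt; then 18, 80 °C
Reagents that add atoms: 2,4,6-trichlorobenzoyl chloride, O=C(Cl)c1c(Cl)cc(Cl)cc1Cl (atoms carried only as far as 20)
Why: Yamaguchi-type esterification without a nucleophilic catalyst should acylate the secondary C1 hydroxyl at the angeloyl carbonyl and keep the Z geometry, the tertiary C9 hydroxyl being too hindered and O5 silylated.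

Step 12
Reactants: 21 (1S,2S,6R,7S,10R)-6-[(tert-butyldimethylsilyl)oxy]-10-hydroxy-4,7-dimethyl-10-(propan-2-yl)bicyclo[5.3.0]dec-4-en-2-yl (2Z)-2-methylbut-2-enoate
Product: 22 (1S,2S,6R,7S,10R)-6,10-dihydroxy-4,7-dimethyl-10-(propan-2-yl)bicyclo[5.3.0]dec-4-en-2-yl (2Z)-2-methylbut-2-enoate
Conditions: HF·pyridine, pyridine, THF, 0 °C → rt
Reagents that add atoms: none
Why: Fluoride desilylation under buffered conditions should free the allylic C5 hydroxyl without acyl migration or isomerisation of the angelate.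

Step 13
Reactants: 22 (1S,2S,6R,7S,10R)-6,10-dihydroxy-4,7-dimethyl-10-(propan-2-yl)bicyclo[5.3.0]dec-4-en-2-yl (2Z)-2-methylbut-2-enoate
Product: 23 target
Conditions: VO(acac)2 (cat.), tBuOOH, CH2Cl2, 0 °C → rt
Reagents that add atoms: tert-butyl hydroperoxide, CC(C)(C)OO
Why: Hydroxyl-directed vanadium-catalysed epoxidation should deliver oxygen to C3=C4 of the cycloheptenol from the face of the C5 hydroxyl (syn epoxy alcohol) and ignore the electron-poor angelate alkene.

**Compound list**

1 | geranyl acetate, (2E)-3,7-dimethylocta-2,6-dien-1-yl acetate | CC(C)=CCC/C(C)=C/COC(C)=O | starting material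
2 | (2E)-6,7-epoxy-3,7-dimethyloct-2-en-1-yl acetate (racemic at the epoxide CH) | CC1(C)OC1CC/C(C)=C/COC(C)=O | intermediate
3 | (2E)-3,7-dimethyl-6-oxooct-2-en-1-yl acetate | CC(C)C(=O)CC/C(C)=C/COC(C)=O | intermediate
4 | bis(pinacolato)diboron | CC1(C)OB(OC1(C)C)B1OC(C)(C)C(C)(C)O1 | starting material
5 | (6E)-2,6-dimethyl-8-(4,4,5,5-tetramethyl-1,3,2-dioxaborolan-2-yl)oct-6-en-3-one | CC(C)C(=O)CC/C(C)=C/CB1OC(C)(C)C(C)(C)O1 | intermediate
6 | (2E)-but-2-enal | C/C=C/C=O | starting material
7 | (6S,7R,8E)-6-ethenyl-2,6-dimethyl-7-[(4,4,5,5-tetramethyl-1,3,2-dioxaborolan-2-yl)oxy]dec-8-en-3-one (not isolated) | C/C=C/[C@@H](OB1OC(C)(C)C(C)(C)O1)[C@@](C=C)(C)CCC(=O)C(C)C | intermediate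
8 | (6S,7R,8E)-6-ethenyl-7-hydroxy-2,6-dimethyldec-8-en-3-one | C/C=C/[C@@H](O)[C@@](C=C)(C)CCC(=O)C(C)C | intermediate
9 | (6S,7R,8E)-7-[(tert-butyldimethylsilyl)oxy]-6-ethenyl-2,6-dimethyldec-8-en-3-one | C/C=C/[C@@H](O[Si](C)(C)C(C)(C)C)[C@@](C=C)(C)CCC(=O)C(C)C | intermediate
10 | (6R,7R,8E)-6-[2-(1,3,2-benzodioxaborol-2-yl)ethyl]-7-[(tert-butyldimethylsilyl)oxy]-2,6-dimethyldec-8-en-3-one (not isolated) | C/C=C/[C@@H](O[Si](C)(C)C(C)(C)C)[C@@](CCB1Oc2ccccc2O1)(C)CCC(=O)C(C)C | intermediate
11 | (6S,7R,8E)-7-[(tert-butyldimethylsilyl)oxy]-6-(2-hydroxyethyl)-2,6-dimethyldec-8-en-3-one | C/C=C/[C@@H](O[Si](C)(C)C(C)(C)C)[C@@](CCO)(C)CCC(=O)C(C)C | intermediate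
12 | (3S)-3-{(1R,2E)-1-[(tert-butyldimethylsilyl)oxy]but-2-en-1-yl}-3,7-dimethyl-6-oxooctanal (not isolated) | C/C=C/[C@@H](O[Si](C)(C)C(C)(C)C)[C@@](CC=O)(C)CCC(=O)C(C)C | intermediate
13 | (3S)-3-{(1R,2E)-1-[(tert-butyldimethylsilyl)oxy]but-2-en-1-yl}-3,7-dimethyl-6-oxooctanoic acid | C/C=C/[C@@H](O[Si](C)(C)C(C)(C)C)[C@@](CC(=O)O)(C)CCC(=O)C(C)C | intermediate
14 | (1R,2S,5R)-2-{(1R,2E)-1-[(tert-butyldimethylsilyl)oxy]but-2-en-1-yl}-2-methyl-5-(propan-2-yl)-6-oxabicyclo[3.2.0]heptan-7-one | C/C=C/[C@@H](O[Si](C)(C)C(C)(C)C)[C@@]1(C)CC[C@]2(C(C)C)OC(=O)[C@H]12 | intermediate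
15 | (2-methylprop-2-en-1-yl)magnesium chloride | CC(=C)C[Mg]Cl | starting material
16 | (1R,2S,5R)-2-{(1R,2E)-1-[(tert-butyldimethylsilyl)oxy]but-2-en-1-yl}-5-hydroxy-2-methyl-5-(propan-2-yl)cyclopentane-1-carbaldehyde (not isolated, present as its aluminium alkoxide) | C/C=C/[C@@H](O[Si](C)(C)C(C)(C)C)[C@@]1(C)CC[C@@](O)(C(C)C)[C@@H]1C=O | intermediate
17 | (1R,2S,3S)-3-{(1R,2E)-1-[(tert-butyldimethylsilyl)oxy]but-2-en-1-yl}-2-[(1S)-1-hydroxy-3-methylbut-3-en-1-yl]-3-methyl-1-(propan-2-yl)cyclopentan-1-ol | C/C=C/[C@@H](O[Si](C)(C)C(C)(C)C)[C@@]1(C)CC[C@@](O)(C(C)C)[C@@H]1[C@@H](O)CC(C)=C | intermediate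
18 | (1S,2S,6R,7S,10R)-6-[(tert-butyldimethylsilyl)oxy]-4,7-dimethyl-10-(propan-2-yl)bicyclo[5.3.0]dec-4-ene-2,10-diol | O[C@H]1CC(C)=C[C@@H](O[Si](C)(C)C(C)(C)C)[C@@]2(C)CC[C@@](O)(C(C)C)[C@H]12 | intermediate
19 | angelic acid, (2Z)-2-methylbut-2-enoic acid | C/C=C(/C)C(=O)O | starting material
20 | (2Z)-2-methylbut-2-enoic 2,4,6-trichlorobenzoic anhydride (not isolated) | C/C=C(/C)C(=O)OC(=O)c1c(Cl)cc(Cl)cc1Cl | intermediate
21 | (1S,2S,6R,7S,10R)-6-[(tert-butyldimethylsilyl)oxy]-10-hydroxy-4,7-dimethyl-10-(propan-2-yl)bicyclo[5.3.0]dec-4-en-2-yl (2Z)-2-methylbut-2-enoate | C/C=C(/C)C(=O)O[C@H]1CC(C)=C[C@@H](O[Si](C)(C)C(C)(C)C)[C@@]2(C)CC[C@@](O)(C(C)C)[C@H]12 | intermediate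
22 | (1S,2S,6R,7S,10R)-6,10-dihydroxy-4,7-dimethyl-10-(propan-2-yl)bicyclo[5.3.0]dec-4-en-2-yl (2Z)-2-methylbut-2-enoate | C/C=C(/C)C(=O)O[C@H]1CC(C)=C[C@@H](O)[C@@]2(C)CC[C@@](O)(C(C)C)[C@H]12 | intermediate
23 | (1S,2S,4R,5S,6S,7S,10R)-4,5-epoxy-6,10-dihydroxy-4,7-dimethyl-10-(propan-2-yl)bicyclo[5.3.0]decan-2-yl (2Z)-2-methylbut-2-enoate | C/C=C(/C)C(=O)O[C@H]1C[C@@]2(C)O[C@H]2[C@@H](O)[C@@]2(C)CC[C@@](O)(C(C)C)[C@H]12 | target

**Summary**

Total step count: 13. Longest linear sequence: 13 steps (geranyl acetate 1 to target 23).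

Steps most likely to fail:

Step 8. The acylammonium enolate at C10 is neopentylic to the quaternary C6 and may add too slowly to the α-branched ketone, so that oligomerisation of the activated acid or poor facial discrimination with respect to C6 takes over. The fallback sets out from acid 13 and replaces the lactonisation by a chelated thioester aldol. Thiophenol, DCC and DMAP should give S-phenyl (3S)-3-{(1R,2E)-1-[(tert-butyldimethylsilyl)oxy]but-2-en-1-yl}-3,7-dimethyl-6-oxooctanethioate F1. Soft enolisation with MgBr2·OEt2 and iPr2NEt in CH2Cl2 should enolise the thioester selectively and close the ring through a magnesium-bridged transition state to the cis β-hydroxy thioester S-phenyl (1R,2S,5R)-2-{(1R,2E)-1-[(tert-butyldimethylsilyl)oxy]but-2-en-1-yl}-5-hydroxy-2-methyl-5-(propan-2-yl)cyclopentane-1-carbothioate F2. DIBAL-H at −78 °C should then reduce F2 to hydroxy aldehyde 16, where the route is rejoined before the Grignard addition of step 9.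

Step 9. Over-reduction of the released aldehyde, retro-aldol opening of the tertiary β-oxido aldehyde or poor facial selectivity in the addition may erode the C1 centre. The fallback sets out from β-lactone 14 and sets C1 after ring closure. MeNH(OMe)·HCl and Me2AlCl should open 14 to the Weinreb amide (1R,2S,5R)-2-{(1R,2E)-1-[(tert-butyldimethylsilyl)oxy]but-2-en-1-yl}-5-hydroxy-N-methoxy-N,2-dimethyl-5-(propan-2-yl)cyclopentane-1-carboxamide F3. Reagent 15 should convert F3 into the ketone 1-[(1R,2S,5R)-2-{(1R,2E)-1-[(tert-butyldimethylsilyl)oxy]but-2-en-1-yl}-5-hydroxy-2-methyl-5-(propan-2-yl)cyclopentyl]-3-methylbut-3-en-1-one F4. Ring-closing metathesis as in step 10 should give (1R,6R,7S,10R)-6-[(tert-butyldimethylsilyl)oxy]-10-hydroxy-4,7-dimethyl-10-(propan-2-yl)bicyclo[5.3.0]dec-4-en-2-one F5. An Evans–Saksena reduction with Me4NBH(OAc)3 in AcOH/MeCN should deliver hydride from the boron bound to O9, which lies on the ketone face opposite to H10, and return to the route at diol 18.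

Step 4. Allyl transfer from the hindered γ,γ-disubstituted boronate may be slow and the enantiofacial discrimination on the enal insufficient. The fallback sets out from acetate 3 and moves the stereocontrol from a catalyst to a covalent auxiliary on boron. Palladium-catalysed borylation of 3 with tetrahydroxydiboron should give [(2E)-3,7-dimethyl-6-oxooct-2-en-1-yl]boronic acid F6. Condensation with diisopropyl (2R,3R)-tartrate over MgSO4 should give diisopropyl (4R,5R)-2-[(2E)-3,7-dimethyl-6-oxooct-2-en-1-yl]-1,3,2-dioxaborolane-4,5-dicarboxylate F7. Reaction of F7 with aldehyde 6 in toluene at −78 °C with 4 Å molecular sieves (tartrate-controlled Si-face allylboration through the same chair transition state) should return to the route at alcohol 8.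

Further compounds
F1 | step 8 | S-phenyl (3S)-3-{(1R,2E)-1-[(tert-butyldimethylsilyl)oxy]but-2-en-1-yl}-3,7-dimethyl-6-oxooctanethioate | C/C=C/[C@@H](O[Si](C)(C)C(C)(C)C)[C@@](CC(=O)Sc1ccccc1)(C)CCC(=O)C(C)C
F2 | step 8 | S-phenyl (1R,2S,5R)-2-{(1R,2E)-1-[(tert-butyldimethylsilyl)oxy]but-2-en-1-yl}-5-hydroxy-2-methyl-5-(propan-2-yl)cyclopentane-1-carbothioate | C/C=C/[C@@H](O[Si](C)(C)C(C)(C)C)[C@@]1(C)CC[C@@](O)(C(C)C)[C@@H]1C(=O)Sc1ccccc1
F3 | step 9 | (1R,2S,5R)-2-{(1R,2E)-1-[(tert-butyldimethylsilyl)oxy]but-2-en-1-yl}-5-hydroxy-N-methoxy-N,2-dimethyl-5-(propan-2-yl)cyclopentane-1-carboxamide | C/C=C/[C@@H](O[Si](C)(C)C(C)(C)C)[C@@]1(C)CC[C@@](O)(C(C)C)[C@@H]1C(=O)N(C)OC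
F4 | step 9 | 1-[(1R,2S,5R)-2-{(1R,2E)-1-[(tert-butyldimethylsilyl)oxy]but-2-en-1-yl}-5-hydroxy-2-methyl-5-(propan-2-yl)cyclopentyl]-3-methylbut-3-en-1-one | C/C=C/[C@@H](O[Si](C)(C)C(C)(C)C)[C@@]1(C)CC[C@@](O)(C(C)C)[C@@H]1C(=O)CC(C)=C
F5 | step 9 | (1R,6R,7S,10R)-6-[(tert-butyldimethylsilyl)oxy]-10-hydroxy-4,7-dimethyl-10-(propan-2-yl)bicyclo[5.3.0]dec-4-en-2-one | O=C1CC(C)=C[C@@H](O[Si](C)(C)C(C)(C)C)[C@@]2(C)CC[C@@](O)(C(C)C)[C@H]12
F6 | step 4 | [(2E)-3,7-dimethyl-6-oxooct-2-en-1-yl]boronic acid | CC(C)C(=O)CC/C(C)=C/CB(O)O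
F7 | step 4 | diisopropyl (4R,5R)-2-[(2E)-3,7-dimethyl-6-oxooct-2-en-1-yl]-1,3,2-dioxaborolane-4,5-dicarboxylate | CC(C)C(=O)CC/C(C)=C/CB1O[C@@H](C(=O)OC(C)C)[C@H](C(=O)OC(C)C)O1
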